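## Structural features

The target is a 2-aryl-3-methyl-2,3-dihydro-1,4-benzodioxine. Ring A (the benzo ring, C4a to C8a) carries a methoxy group at C5 and an allyl group at C7, the dioxane ring (O1, C2, C3, O4) is fused to it at C4a/C8a, and ring B, a 4-hydroxy-3,5-dimethoxyphenyl group, sits on C2. C2 (aryl, bonded to O1) and C3 (methyl, bonded to O4) are adjacent stereocentres, both R, so aryl and methyl are trans on the dioxane ring. Ring A is unsymmetrical, which adds a regiochemical problem: O1, which carries the benzylic carbon, is on C8a next to C8–H, while O4 is on C4a, between C8a and the methoxy-bearing C5. The fragile parts are the allyl group (migration into conjugation under strong base or metal hydrides, loss under hydrogenation) and the C2–O1 bond. Once the ring B phenol is free, C2–O1 is a para-hydroxybenzyl aryl ether that can ionise reversibly through a quinone methide. This makes C2 thermodynamically correctable towards trans, whereas C3 has no such escape and must be set absolutely; the real difficulty is to join the two ring A oxygens to the correct carbons of a C2–C3 unit whose C3 configuration is secure. The key step exploits the fact that C4a is para to C7: with an ester at C7 in place of allyl, a bromide on C4a is activated for C–O bond formation by the C3 oxygen, and ring A then derives from a 4-bromo-3,5-dihydroxybenzoate whose two hydroxyl groups are equivalent.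

## Logic of the disconnections

**15 to 14.** Cut: the O–CH2 bond of an acetal on the ring B oxygen. Reason: the free phenol is what makes C2–O1 labile, so it is released last. Gain: every earlier intermediate is a plain aryl alkyl ether, inert to base, hydride and palladium. Demand: the unmasking must spare the allyl group; dilute acid does, and any reversible ionisation at C2 can only end in the more stable trans ring.

**14 to 12 and 13.** Cut: the CH2–CH bond between the benzylic carbon on C7 and the vinyl group. Reason: the alkene then enters in the last carbon–carbon bond formation and never meets base or hydride. Gain: the C7 side chain shrinks to one carbon. Demand: a base-free coupling that does not move the double bond into conjugation.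

**12 to 11 to 10.** No skeletal bond is cut; the C–Br bond and then the two benzylic C–H bonds are traced back to an ester carbonyl. Reason: an ester at C7 is the acceptor that the ring closure needs para to C4a. Gain: the handle for the allyl group and the activating group of the key step are the same atom. Demand: a hydride reduction and a neutral bromination that leave the acetal and the benzylic ether alone.

**10 to 9.** Cut: O4–C4a, the aryl–oxygen bond para to the ester. Reason: neither C2 nor C3 is touched, so a threo ether alcohol must give the trans ring. Gain: the dioxane opens to an acyclic compound with one free hydroxyl and one halide. Demand: a secondary alkoxide must attack a bromide flanked by two oxygen substituents, in a molecule that offers the alkoxide nothing else to attack. This demand fixes the protecting group on ring B. An acyl group was set aside for three reasons: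
- beside a caesium alkoxide at 110 °C, acyl transfer would free a phenoxide para to the benzylic aryl ether, which fragments through the quinone methide;
- it would be stripped during the ester reduction, leaving the phenol bare through bromination and coupling;
- it makes ring B an acceptor and weakens the benzylic preference needed in the next disconnection.

An acetal has none of these faults, at the cost of one extra step.

**9 to 6 and 8.** Cut: O1–C2. Reason: the benzylic carbon of a cis-epoxide is the electrophile and the phenol oxygen the nucleophile, so one inversion converts cis into threo while C3 is untouched. Gain: two fragments of similar size, with C3 already set. Demand: attack at the benzylic carbon with clean inversion; the ether donor on ring B favours it.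

**8 to 7.** Cut: the O–CH3 bond at C5. Reason: the diol is symmetric, so either hydroxyl gives the same monoether and ring A has no regiochemical question. Gain: a commercial arene. Demand: mono-alkylation, which is only statistically controlled.

**6 to 5.** Cut: both C–O bonds of the oxirane. Reason: oxygen transfer to a Z-alkene from a chiral salen manganese oxo species sets C3. Gain: an achiral alkene. Demand: facial control and retention of the cis geometry.

**5 to 2 and 3.** Cut: the C=C bond, through ylide 4. Reason: a non-stabilised ylide gives the Z-alkene kinetically. Gain: a commercial aldehyde and a commercial phosphonium salt. Demand: salt-free conditions for Z-selectivity.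

**2 to 1.** Cut: the O–CH2 bond of the acetal. Gain: a commercial phenol aldehyde. Demand: none beyond a clean O-alkylation.

## Other disconnections considered

**Alternative 1:** The cut is the other aryl–oxygen bond of the dioxane, O1–C8a, so the oxygen on C3 is already an aryl ether and the benzylic C2 hydroxyl is the nucleophile.
- Forward step: the bromo alcohol A2, (1R,2R)-2-[2-bromo-6-methoxy-4-(prop-2-en-1-yl)phenoxy]-1-[3,5-dimethoxy-4-(methoxymethoxy)phenyl]propan-1-ol, would be heated with CuI, 3,4,7,8-tetramethyl-1,10-phenanthroline and Cs2CO3. It should give A1, (2R,3R)-2-[3,5-dimethoxy-4-(methoxymethoxy)phenyl]-5-methoxy-3-methyl-7-(prop-2-en-1-yl)-2,3-dihydro-1,4-benzodioxine, which is the same compound as 14.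
- In its favour: the allyl group is on ring A from the start, so the three steps from ester to allyl fall away and A1 is one deprotection from the target. The bromide in A2 has only one ortho substituent. C3 could come from the chiral pool by an invertive aryl ether formation, so its purity would not depend on a catalyst.
- Against it: the bromide sits on an electron-rich ring with no acceptor. The nucleophile is a hindered benzylic alkoxide that copper can oxidise to the aryl ketone. The allyl group must survive carbonate at 110 °C. The threo relation in A2 would rest on a diastereoselective ketone reduction.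
- Comparison: on structure, the alternative is better at the halide (less hindered) and the chosen plan is better in activation and in the nucleophile. On mechanism the two are equal, the same reaction class. On step economy the alternative is better by about two or three steps. The chosen plan is preferred because the allyl group is never exposed to hot base and because the regiochemistry on ring A is settled by symmetry.

**Alternative 2:** The cut is C3–O4 together with one C–H bond of the methyl group, which traces C3 back to the internal carbon of a vinyl group.
- Forward step: the phenol A4, 4-bromo-2-{[(1S)-1-[3,5-dimethoxy-4-(triisopropylsilyloxy)phenyl]prop-2-en-1-yl]oxy}-6-methoxyphenol, would be treated with Co(salen), N-fluoro-2,4,6-trimethylpyridinium tetrafluoroborate and PhSiH3. A cobalt hydride passes a hydrogen atom to the terminal alkene carbon, the secondary radical at C3 is oxidised through an alkylcobalt species, and the ring A phenol captures it in a 6-exo closure. The product would be A3, (2R,3R)-7-bromo-2-[3,5-dimethoxy-4-(triisopropylsilyloxy)phenyl]-5-methoxy-3-methyl-2,3-dihydro-1,4-benzodioxine.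
- In its favour: near-neutral conditions at room temperature with no hindered aryl halide to activate, which is better than the chosen plan. The ring closure creates the methyl group and a stereocentre. Only C2 must be set beforehand, for instance with [Ir(cod)Cl]2 and a chiral phosphoramidite in an allylic etherification. The bromide at C7 allows direct allylation.
- Against it: C3 would be set only by induction from C2. A cis closure cannot be repaired, because later equilibration at C2 would lead into the enantiomeric trans series. The cation equivalent at C3 lies next to a carbon bearing an ether oxygen and an electron-rich aryl group, so a hydride shift to an oxocarbenium ion or an aryl shift are credible diversions. The oxidant may also attack the phenol.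
- Comparison: on structure, the chosen plan carries both centres into the ring closure unchanged, while the alternative builds one there, which is more economical but less safe. On mechanism, the alternative is milder but less supported for allylic aryl ethers with a phenol nucleophile. On step economy the alternative is equal or better.

**Alternative 3:** The cut removes O1–C2 and C2–C3 together, tracing C2 back to a carbene carbon inserted into an O–C bond of a five-membered acetal.
- Forward step: the diazo compound A7, 4-(diazomethyl)-2,6-dimethoxyphenyl acetate, would be decomposed by a chiral dirhodium tetracarboxylate such as Rh2(S-DOSP)4 in the presence of the acetal A6, 6-bromo-4-methoxy-2-methyl-1,3-benzodioxole. The acetal oxygen far from the methoxy group adds to the rhodium carbene, and a Stevens-type [1,2]-shift of the acetal carbon from that oxygen to the former carbene carbon widens the dioxole to the dioxane. The product would be A5, 4-[(2R,3R)-7-bromo-5-methoxy-3-methyl-2,3-dihydro-1,4-benzodioxin-2-yl]-2,6-dimethoxyphenyl acetate.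
- In its favour: two skeletal bonds and both stereocentres in one step from two simple pieces. In convergence and step count it is better than the chosen plan and than the other two alternatives.
- Against it: A7 has no acceptor group and is prone to azine and stilbene formation. The oxygens of a catechol acetal are weak donors and differ only through the neighbouring methoxy group. The shift is likely to occur after the metal has left, so the catalyst can hardly pass on its chirality. The acetal carbon of A6 is racemic, so both the relative and the absolute configuration at C3, the centre that cannot be corrected, would be open. Allylation and deacetylation would still follow.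
- Comparison: on structure, the chosen plan gives every stereocentre a defined origin and the alternative does not. On mechanism, the chosen plan rests on a well-known reaction class and the alternative on an untested substrate pairing. On step economy the alternative is clearly better.

Key step: step 6

Remark on the chemistry: ring positions in all intermediates carry the locants of the target (O1, C2 aryl, C3 methyl, O4, C5 methoxy, C7 side chain); strict nomenclature would number ester 10 and alcohol 11 the other way round (3-aryl-8-methoxy-2-methyl, substituent at C6), the structure being the same.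

Assumption: the (S,S) enantiomer of the salen manganese chloride catalyst is taken to give the (2S,3R) epoxide, by analogy with its known sense on other cis-β-alkylstyrenes; if the sense were opposite, the (R,R) catalyst would be used.

## Route

Step 1
Reactants: 1 syringaldehyde (4-hydroxy-3,5-dimethoxybenzaldehyde)
Product: 2 3,5-dimethoxy-4-(methoxymethoxy)benzaldehyde
Conditions: MOMCl, i-Pr2NEt, CH2Cl2, 0 °C → rt
Reagents that add atoms: chloromethyl methyl ether, COCCl
Why: Williamson-type O-alkylation of the hindered but acidic phenol gives the aryl acetal, which should be inert to ylide, hypochlorite, carbonate at 110 °C, hydride and palladium, and which as an ether donor keeps the future benzylic carbon the more electrophilic epoxide carbon.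

Step 2
Reactants: 2 3,5-dimethoxy-4-(methoxymethoxy)benzaldehyde; 3 ethyltriphenylphosphonium bromide
Product: 5 1,3-dimethoxy-2-(methoxymethoxy)-5-[(1Z)-prop-1-en-1-yl]benzene, via ethylidenetriphenylphosphorane 4 (not isolated)
Conditions: KN(SiMe3)2, THF, 0 °C; then 2, −78 °C → rt
Reagents that add atoms: none
Why: Wittig olefination with a non-stabilised ylide under lithium-free conditions should be kinetically Z-selective through the cis-oxaphosphetane; residual E isomer would be removed on AgNO3-impregnated silica and is in any case a poor substrate for step 3.

Step 3
Reactants: 5 1,3-dimethoxy-2-(methoxymethoxy)-5-[(1Z)-prop-1-en-1-yl]benzene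
Product: 6 (2S,3R)-2-[3,5-dimethoxy-4-(methoxymethoxy)phenyl]-3-methyloxirane (cis)
Conditions: [(S,S)-N,N'-bis(3,5-di-tert-butylsalicylidene)cyclohexane-1,2-diamine]MnCl (5 mol %), 4-phenylpyridine N-oxide, aq NaOCl (pH 11.3), CH2Cl2, 0 °C
Reagents that add atoms: sodium hypochlorite, [Na+].[O-]Cl
Why: Jacobsen–Katsuki epoxidation of a cis-disubstituted aryl alkene: side-on approach to the oxo-manganese species of the (S,S) catalyst should put oxygen on the face that gives the (2S,3R) cis-epoxide. The first C–O bond forms at the methyl-bearing carbon, so this centre (the future C3) carries the enantioselectivity, while any leak through the benzylic radical to the trans-epoxide changes only the benzylic centre, which is correctable later.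

Step 4
Reactants: 7 methyl 4-bromo-3,5-dihydroxybenzoate
Product: 8 methyl 4-bromo-3-hydroxy-5-methoxybenzoate
Conditions: MeI (1.0 equiv), K2CO3 (1.0 equiv), DMF, 0 °C → rt
Reagents that add atoms: iodomethane, CI
Why: Williamson mono-O-methylation of a diol with two equivalent hydroxyl groups, so either one gives the same product; the monoether should be separable from recovered diol (recycled) and from the dimethyl ether, the yield being limited statistically.

Step 5
Reactants: 6 (2S,3R)-2-[3,5-dimethoxy-4-(methoxymethoxy)phenyl]-3-methyloxirane; 8 methyl 4-bromo-3-hydroxy-5-methoxybenzoate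
Product: 9 methyl 4-bromo-3-{[(1R,2R)-1-[3,5-dimethoxy-4-(methoxymethoxy)phenyl]-2-hydroxypropyl]oxy}-5-methoxybenzoate
Conditions: Cs2CO3 (0.5 equiv), DMF, 80 °C
Reagents that add atoms: none
Why: SN2 opening of the aryl epoxide by the caesium phenoxide at the benzylic carbon with inversion (2S becomes 1R) and no change at the methyl-bearing carbon, so the cis-epoxide should give the threo (1R,2R) ether alcohol. Benzylic attack is favoured electronically by the ether-substituted aryl group, as in phenoxide openings of 3-arylglycidols; the regioisomer and any erythro isomer from residual trans-epoxide would be removed by chromatography here.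

Step 6
Reactants: 9 methyl 4-bromo-3-{[(1R,2R)-1-[3,5-dimethoxy-4-(methoxymethoxy)phenyl]-2-hydroxypropyl]oxy}-5-methoxybenzoate
Product: 10 methyl (2R,3R)-2-[3,5-dimethoxy-4-(methoxymethoxy)phenyl]-5-methoxy-3-methyl-2,3-dihydro-1,4-benzodioxine-7-carboxylate
Conditions: CuI (10 mol %), 1,10-phenanthroline (20 mol %), Cs2CO3 (2 equiv), toluene, 110 °C
Reagents that add atoms: none
Why: Cs2CO3 deprotonates the C3 hydroxyl and the phenanthroline-bound monovalent copper alkoxide forms; this adds oxidatively to the C4a–Br bond, which the para ester makes electron-poor, and C–O reductive elimination from the trivalent copper aryl alkoxide forms O4–C4a and returns the catalyst. The closest known reaction type is the copper-catalysed Ullmann-type O-arylation of secondary alcohols, in particular the cyclisation of 2-(2-halophenoxy)ethanols to 1,4-benzodioxanes. The dioxane ring closes in a 6-exo mode at the trigonal C4a, with the bromide leaving outside the new ring and the O1–C2–C3 tether holding the alkoxide next to the halide, which should offset the two ortho substituents. No stereocentre is created and no bond to C2 or C3 is broken, so the threo (1R,2R) ether alcohol must give the trans (2R,3R) ring. The selectivity needed is C–O coupling in preference to reduction of the C–Br bond, attack on an ester, or expulsion of the aryloxide from C2 by the neighbouring alkoxide. It is secured by the activated bromide, the six-membered transition state, the single free hydroxyl and the absence of any acyl group or free phenol on ring B.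

Step 7
Reactants: 10 methyl (2R,3R)-2-[3,5-dimethoxy-4-(methoxymethoxy)phenyl]-5-methoxy-3-methyl-2,3-dihydro-1,4-benzodioxine-7-carboxylate
Product: 11 [(2R,3R)-2-[3,5-dimethoxy-4-(methoxymethoxy)phenyl]-5-methoxy-3-methyl-2,3-dihydro-1,4-benzodioxin-7-yl]methanol
Conditions: i-Bu2AlH, CH2Cl2, −78 → 0 °C; aq potassium sodium tartrate work-up
Reagents that add atoms: none
Why: Hydride reduction of the methyl ester through the aldehyde to the benzylic alcohol; the aryl ethers, the acetal and both stereocentres are inert to the aluminium hydride.

Step 8
Reactants: 11 [(2R,3R)-2-[3,5-dimethoxy-4-(methoxymethoxy)phenyl]-5-methoxy-3-methyl-2,3-dihydro-1,4-benzodioxin-7-yl]methanol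
Product: 12 (2R,3R)-7-(bromomethyl)-2-[3,5-dimethoxy-4-(methoxymethoxy)phenyl]-5-methoxy-3-methyl-2,3-dihydro-1,4-benzodioxine
Conditions: CBr4, PPh3, CH2Cl2, 0 °C
Reagents that add atoms: tetrabromomethane, BrC(Br)(Br)Br
Why: Appel reaction: bromide displaces the alkoxyphosphonium group at the primary benzylic carbon under neutral conditions, which should spare the acid-sensitive acetal and the benzylic C2–O1 ether; the bromide would be used directly in step 9.

Step 9
Reactants: 12 (2R,3R)-7-(bromomethyl)-2-[3,5-dimethoxy-4-(methoxymethoxy)phenyl]-5-methoxy-3-methyl-2,3-dihydro-1,4-benzodioxine; 13 tributyl(vinyl)stannane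
Product: 14 (2R,3R)-2-[3,5-dimethoxy-4-(methoxymethoxy)phenyl]-5-methoxy-3-methyl-7-(prop-2-en-1-yl)-2,3-dihydro-1,4-benzodioxine
Conditions: Pd(PPh3)4 (5 mol %), toluene, 90 °C
Reagents that add atoms: none
Why: Stille coupling: zerovalent palladium adds oxidatively to the benzylic C–Br bond, the vinyl group is transferred from tin and reductive elimination gives the allylarene; the base-free medium should keep the double bond out of conjugation.

Step 10
Reactants: 14 (2R,3R)-2-[3,5-dimethoxy-4-(methoxymethoxy)phenyl]-5-methoxy-3-methyl-7-(prop-2-en-1-yl)-2,3-dihydro-1,4-benzodioxine
Product: 15 4-[(2R,3R)-5-methoxy-3-methyl-7-(prop-2-en-1-yl)-2,3-dihydro-1,4-benzodioxin-2-yl]-2,6-dimethoxyphenol (CNP0116579.1)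
Conditions: 3 M HCl (aq), THF, 40 °C
Reagents that add atoms: none
Why: Acid-catalysed hydrolysis of the aryl methoxymethyl acetal through its oxocarbenium ion; dilute aqueous acid should leave the allyl group alone. If the C2–O1 bond ionises reversibly through the para-quinone methide once the phenol is free, it recloses to the more stable trans ring, so this step would also level any minor C2 epimer carried along.

## Compound list

1 | syringaldehyde (4-hydroxy-3,5-dimethoxybenzaldehyde) | COc1cc(C=O)cc(OC)c1O | starting material
2 | 3,5-dimethoxy-4-(methoxymethoxy)benzaldehyde | COCOc1c(OC)cc(C=O)cc1OC | intermediate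
3 | ethyltriphenylphosphonium bromide | CC[P+](c1ccccc1)(c1ccccc1)c1ccccc1.[Br-] | starting material
4 | ethylidenetriphenylphosphorane (ylide, not isolated) | CC=P(c1ccccc1)(c1ccccc1)c1ccccc1 | intermediate
5 | 1,3-dimethoxy-2-(methoxymethoxy)-5-[(1Z)-prop-1-en-1-yl]benzene | C/C=C\c1cc(OC)c(OCOC)c(OC)c1 | intermediate
6 | (2S,3R)-2-[3,5-dimethoxy-4-(methoxymethoxy)phenyl]-3-methyloxirane | O1[C@@H](c2cc(OC)c(OCOC)c(OC)c2)[C@H]1C | intermediate
7 | methyl 4-bromo-3,5-dihydroxybenzoate | COC(=O)c1cc(O)c(Br)c(O)c1 | starting material
8 | methyl 4-bromo-3-hydroxy-5-methoxybenzoate | COC(=O)c1cc(O)c(Br)c(OC)c1 | intermediate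
9 | methyl 4-bromo-3-{[(1R,2R)-1-[3,5-dimethoxy-4-(methoxymethoxy)phenyl]-2-hydroxypropyl]oxy}-5-methoxybenzoate | COC(=O)c1cc(OC)c(Br)c(O[C@H](c2cc(OC)c(OCOC)c(OC)c2)[C@@H](C)O)c1 | intermediate
10 | methyl (2R,3R)-2-[3,5-dimethoxy-4-(methoxymethoxy)phenyl]-5-methoxy-3-methyl-2,3-dihydro-1,4-benzodioxine-7-carboxylate (target locants; strictly the 3-aryl-8-methoxy-2-methyl-6-carboxylate) | COC(=O)c1cc(OC)c2c(c1)O[C@H](c1cc(OC)c(OCOC)c(OC)c1)[C@@H](C)O2 | intermediate
11 | [(2R,3R)-2-[3,5-dimethoxy-4-(methoxymethoxy)phenyl]-5-methoxy-3-methyl-2,3-dihydro-1,4-benzodioxin-7-yl]methanol (target locants) | OCc1cc(OC)c2c(c1)O[C@H](c1cc(OC)c(OCOC)c(OC)c1)[C@@H](C)O2 | intermediate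
12 | (2R,3R)-7-(bromomethyl)-2-[3,5-dimethoxy-4-(methoxymethoxy)phenyl]-5-methoxy-3-methyl-2,3-dihydro-1,4-benzodioxine | BrCc1cc(OC)c2c(c1)O[C@H](c1cc(OC)c(OCOC)c(OC)c1)[C@@H](C)O2 | intermediate
13 | tributyl(vinyl)stannane | C=C[Sn](CCCC)(CCCC)CCCC | starting material
14 | (2R,3R)-2-[3,5-dimethoxy-4-(methoxymethoxy)phenyl]-5-methoxy-3-methyl-7-(prop-2-en-1-yl)-2,3-dihydro-1,4-benzodioxine | C=CCc1cc(OC)c2c(c1)O[C@H](c1cc(OC)c(OCOC)c(OC)c1)[C@@H](C)O2 | intermediate
15 | 4-[(2R,3R)-5-methoxy-3-methyl-7-(prop-2-en-1-yl)-2,3-dihydro-1,4-benzodioxin-2-yl]-2,6-dimethoxyphenol | C=CCc1cc(OC)c2c(c1)O[C@H](c1cc(OC)c(O)c(OC)c1)[C@@H](C)O2 | target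

## Step count and least certain steps

Total: 10 steps. Longest linear sequence: 9 steps (steps 1, 2, 3, 5, 6, 7, 8, 9 and 10, from 1); step 4 is a one-step side branch.

**Step 6 (key step).** The most likely failure is slow insertion of copper into a bromide flanked by two oxygen substituents. Reduction of the C–Br bond, or reversal of step 5 (the C3 alkoxide expelling the aryloxide from the benzylic carbon), could then overtake the cyclisation. Fallback, from 9 back to 10: the closure is handed to another metal and another set of elementary steps, a palladium-catalysed intramolecular aryl etherification (Pd(OAc)2, 2-(di-tert-butylphosphino)-1,1'-binaphthyl, Cs2CO3, toluene, 70 °C). Zerovalent palladium adds to hindered aryl bromides at lower temperature than copper, and the bulky phosphine forces C–O reductive elimination from the divalent arylpalladium alkoxide ahead of β-hydride loss. This fallback makes no new compound (F0).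

**Step 5.** The most likely failure is attack of the phenoxide at the methyl-bearing epoxide carbon, or sluggish opening by a hindered, weakly nucleophilic ortho-bromophenoxide. Both carbons are secondary and only the electronic bias favours the benzylic one. Fallback, from 8 back to 9, without alkene 5 or epoxide 6:
- Commercial 4-bromo-2,6-dimethoxyphenol is protected (MOMCl, i-Pr2NEt) as 5-bromo-1,3-dimethoxy-2-(methoxymethoxy)benzene F1.
- Bromine–lithium exchange (n-BuLi, THF, −78 °C) and addition to commercial (R)-2-[(tert-butyldimethylsilyl)oxy]propanal under Felkin–Anh control should favour the anti alcohol (1S,2R)-2-[(tert-butyldimethylsilyl)oxy]-1-[3,5-dimethoxy-4-(methoxymethoxy)phenyl]propan-1-ol F2, which is separated from its syn isomer.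
- Mitsunobu etherification with 8 (PPh3, diisopropyl azodicarboxylate, toluene, 0 °C → rt) inverts the benzylic centre and should give methyl 4-bromo-3-{[(1R,2R)-2-[(tert-butyldimethylsilyl)oxy]-1-[3,5-dimethoxy-4-(methoxymethoxy)phenyl]propyl]oxy}-5-methoxybenzoate F3.
- n-Bu4NF in THF then frees the C2 hydroxyl to give 9.

The only free hydroxyl is benzylic, so the regiochemistry is unambiguous, and C3 comes from the chiral pool. The same sequence would therefore also answer a shortfall in the enantioselectivity of step 3.

**Step 2.** The most likely failure is erosion of Z-selectivity by equilibration of the oxaphosphetane. The E-alkene that results would give trans-epoxide of low enantiomeric purity in step 3 and so threaten C3. Fallback, from 2 back to 5: the geometry is set by syn-hydrogenation of an alkyne instead of by olefination.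
- Corey–Fuchs reaction of 2 (CBr4, PPh3, CH2Cl2, 0 °C) gives 5-(2,2-dibromoethenyl)-1,3-dimethoxy-2-(methoxymethoxy)benzene F4.
- n-BuLi (2 equiv, THF, −78 °C) followed by MeI gives 1,3-dimethoxy-2-(methoxymethoxy)-5-(prop-1-yn-1-yl)benzene F5.
- Semi-hydrogenation (H2, Pd on CaCO3 poisoned with Pb(OAc)2, quinoline, EtOAc) should give 5 with the Z geometry.

**Step 4.** The most likely failure is lack of discrimination between the first and the second O-methylation, so that the monoether is only the major part of a three-component mixture. Fallback, from 7 and 6 back to 9: the order of the two ether formations is reversed.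
- Diol 7 in excess (3 equiv, Cs2CO3, DMF, 80 °C) opens epoxide 6 as in step 5 to give methyl 4-bromo-3-{[(1R,2R)-1-[3,5-dimethoxy-4-(methoxymethoxy)phenyl]-2-hydroxypropyl]oxy}-5-hydroxybenzoate F6; the excess diol is recovered.
- MeI and K2CO3 in acetone then methylate the remaining phenol, but not the secondary alcohol, to give 9.

The statistical step disappears, at the cost of one more step on the longest line.

**Step 9.** The most likely failure is migration of the new double bond into conjugation with ring A through a palladium hydride, with homocoupling of the benzylic bromide as a second diversion. Fallback, from 12 back to 14: a copper-catalysed Grignard cross-coupling (vinylmagnesium bromide, CuI 10 mol %, THF, −30 °C) replaces the palladium cycle with an organocuprate substitution at the benzylic carbon. No metal hydride can arise in it, and it is compatible with 12 because the ester has already been reduced. This fallback makes no new compound (F0).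

## Further compounds

F0 | step 6 | none | none
F1 | step 5 | 5-bromo-1,3-dimethoxy-2-(methoxymethoxy)benzene | COCOc1c(OC)cc(Br)cc1OC
F2 | step 5 | (1S,2R)-2-[(tert-butyldimethylsilyl)oxy]-1-[3,5-dimethoxy-4-(methoxymethoxy)phenyl]propan-1-ol | O[C@@H](c1cc(OC)c(OCOC)c(OC)c1)[C@@H](C)O[Si](C)(C)C(C)(C)C
F3 | step 5 | methyl 4-bromo-3-{[(1R,2R)-2-[(tert-butyldimethylsilyl)oxy]-1-[3,5-dimethoxy-4-(methoxymethoxy)phenyl]propyl]oxy}-5-methoxybenzoate | COC(=O)c1cc(OC)c(Br)c(O[C@H](c2cc(OC)c(OCOC)c(OC)c2)[C@@H](C)O[Si](C)(C)C(C)(C)C)c1
F4 | step 2 | 5-(2,2-dibromoethenyl)-1,3-dimethoxy-2-(methoxymethoxy)benzene | COCOc1c(OC)cc(C=C(Br)Br)cc1OC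
F5 | step 2 | 1,3-dimethoxy-2-(methoxymethoxy)-5-(prop-1-yn-1-yl)benzene | CC#Cc1cc(OC)c(OCOC)c(OC)c1
F6 | step 4 | methyl 4-bromo-3-{[(1R,2R)-1-[3,5-dimethoxy-4-(methoxymethoxy)phenyl]-2-hydroxypropyl]oxy}-5-hydroxybenzoate | COC(=O)c1cc(O)c(Br)c(O[C@H](c2cc(OC)c(OCOC)c(OC)c2)[C@@H](C)O)c1
F0 | step 9 | none | none
A1 | alternative 1 | (2R,3R)-2-[3,5-dimethoxy-4-(methoxymethoxy)phenyl]-5-methoxy-3-methyl-7-(prop-2-en-1-yl)-2,3-dihydro-1,4-benzodioxine | C=CCc1cc(OC)c2c(c1)O[C@H](c1cc(OC)c(OCOC)c(OC)c1)[C@@H](C)O2
A2 | alternative 1 | (1R,2R)-2-[2-bromo-6-methoxy-4-(prop-2-en-1-yl)phenoxy]-1-[3,5-dimethoxy-4-(methoxymethoxy)phenyl]propan-1-ol | O[C@H](c1cc(OC)c(OCOC)c(OC)c1)[C@@H](C)Oc1c(OC)cc(CC=C)cc1Br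
A3 | alternative 2 | (2R,3R)-7-bromo-2-[3,5-dimethoxy-4-(triisopropylsilyloxy)phenyl]-5-methoxy-3-methyl-2,3-dihydro-1,4-benzodioxine | Brc1cc(OC)c2c(c1)O[C@H](c1cc(OC)c(O[Si](C(C)C)(C(C)C)C(C)C)c(OC)c1)[C@@H](C)O2
A4 | alternative 2 | 4-bromo-2-{[(1S)-1-[3,5-dimethoxy-4-(triisopropylsilyloxy)phenyl]prop-2-en-1-yl]oxy}-6-methoxyphenol | Oc1c(OC)cc(Br)cc1O[C@H](c1cc(OC)c(O[Si](C(C)C)(C(C)C)C(C)C)c(OC)c1)C=C
A5 | alternative 3 | 4-[(2R,3R)-7-bromo-5-methoxy-3-methyl-2,3-dihydro-1,4-benzodioxin-2-yl]-2,6-dimethoxyphenyl acetate | Brc1cc(OC)c2c(c1)O[C@H](c1cc(OC)c(OC(C)=O)c(OC)c1)[C@@H](C)O2
A6 | alternative 3 | 6-bromo-4-methoxy-2-methyl-1,3-benzodioxole (racemic) | CC1Oc2cc(Br)cc(OC)c2O1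
A7 | alternative 3 | 4-(diazomethyl)-2,6-dimethoxyphenyl acetate | CC(=O)Oc1c(OC)cc(C=[N+]=[N-])cc1OC
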